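## Retrosynthetic overview

- **Enabling feature:** in pyrrolo[2,3-d]pyrimidine numbering, the pyrrole C5=C6 bond lies between C4a and N7. It can be read as a former alkyne attached to C4a, next to an amino nitrogen on C7a. The N7–C6 and C5–aryl bonds can then both be made across that one triple bond.
- **End game:** the uracil ring is carried as a 2,4-dimethoxypyrimidine, both phenols as benzyl ethers, and the C6 aroyl carbonyl as a silyl-protected carbinol.
- **Key disconnection:** the pyrrole ring and the C5 aryl group come from a 5-alkynyl-4-trifluoroacetamidopyrimidine and 1-benzyloxy-4-iodo-2-methoxybenzene by aminopalladation and reductive elimination.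
- **Precursor:** Sonogashira coupling joins 4-amino-5-iodo-2,6-dimethoxypyrimidine to the silylated propargylic alcohol made from O-benzylvanillin and ethynylmagnesium bromide, and N-trifluoroacetylation follows.
- **Ring order:** the pyrimidine and both arenes are purchased, so the pyrrole is the only ring formed.

Key step: step 7

Remark on the chemistry: the target is achiral. The one carbinol carbon carried from the Grignard addition to the oxidation is racemic throughout and is erased there. O-benzylvanillin, ethynylmagnesium bromide solution and 4-iodo-2-methoxyphenol are taken as catalogue items.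

## Route

Step 1
Reactants: 1 4-(benzyloxy)-3-methoxybenzaldehyde; 2 ethynylmagnesium bromide
Product: 3 racemic 1-[4-(benzyloxy)-3-methoxyphenyl]prop-2-yn-1-ol
Conditions: 2 (1.3 equiv, 0.5 M in THF), THF, 0 °C to rt; sat. aq. NH4Cl
Reagents that add atoms: none
Why: 1,2-Addition of an alkynyl Grignard reagent to an aromatic aldehyde is reliable and needs no alkyne protecting group; the new carbinol centre forms without facial control and is racemic, which is harmless because it later becomes the ketone carbon.

Step 2
Reactants: 3 racemic 1-[4-(benzyloxy)-3-methoxyphenyl]prop-2-yn-1-ol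
Product: 4 racemic {1-[4-(benzyloxy)-3-methoxyphenyl]prop-2-yn-1-yl}oxy(tert-butyl)dimethylsilane
Conditions: TBSCl, imidazole, DMF, rt
Reagents that add atoms: tert-butyldimethylsilyl chloride, CC(C)(C)[Si](C)(C)Cl
Why: Imidazole-promoted silylation of a secondary alcohol gives an ether that masks the future ketone, is not ionised by zerovalent palladium as a propargylic ester would be, and shields the oxygen from the later acylation.

Step 3
Reactants: 5 4-amino-2,6-dimethoxypyrimidine
Product: 6 4-amino-5-iodo-2,6-dimethoxypyrimidine
Conditions: NIS, MeCN, rt, dark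
Reagents that add atoms: N-iodosuccinimide, O=C1CCC(=O)N1I
Why: In this electrophilic aromatic iodination, C5 is the only C–H position of the ring and is activated by the amino and methoxy donors, so iodine can only be delivered there.

Step 4
Reactants: 6 4-amino-5-iodo-2,6-dimethoxypyrimidine; 4 racemic {1-[4-(benzyloxy)-3-methoxyphenyl]prop-2-yn-1-yl}oxy(tert-butyl)dimethylsilane
Product: 7 racemic 5-{3-[4-(benzyloxy)-3-methoxyphenyl]-3-(tert-butyldimethylsilyloxy)prop-1-ynyl}-2,6-dimethoxypyrimidin-4-amine
Conditions: PdCl2(PPh3)2 (5 mol %), CuI (10 mol %), Et3N, DMF, 50 °C, Ar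
Reagents that add atoms: none
Why: Sonogashira coupling is well established for 4-amino-5-iodopyrimidines, and coupling the free amine at moderate temperature avoids premature ring closure and keeps the labile trifluoroacetyl group out of the amine-rich medium.

Step 5
Reactants: 7 racemic 5-{3-[4-(benzyloxy)-3-methoxyphenyl]-3-(tert-butyldimethylsilyloxy)prop-1-ynyl}-2,6-dimethoxypyrimidin-4-amine
Product: 8 racemic N-(5-{3-[4-(benzyloxy)-3-methoxyphenyl]-3-(tert-butyldimethylsilyloxy)prop-1-ynyl}-2,6-dimethoxypyrimidin-4-yl)-2,2,2-trifluoroacetamide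
Conditions: (CF3CO)2O, pyridine, CH2Cl2, 0 °C; cold aq. NaHCO3 wash, dried and used promptly
Reagents that add atoms: trifluoroacetic anhydride, O=C(OC(=O)C(F)(F)F)C(F)(F)F
Why: In this N-acylation the very electrophilic anhydride overcomes the low nucleophilicity of the pyrimidinamine, pyridine scavenges the acid so that the benzylic silyl ether survives, and any imide from double acylation should revert to the monoamide in the bicarbonate wash.

Step 6
Reactants: 9 4-iodo-2-methoxyphenol
Product: 10 1-(benzyloxy)-4-iodo-2-methoxybenzene
Conditions: BnBr, K2CO3, DMF, rt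
Reagents that add atoms: benzyl bromide, BrCc1ccccc1
Why: This is a Williamson ether synthesis between a phenoxide and a primary benzylic bromide, and the aryl iodide is inert under these conditions.

Step 7
Reactants: 8 racemic N-(5-{3-[4-(benzyloxy)-3-methoxyphenyl]-3-(tert-butyldimethylsilyloxy)prop-1-ynyl}-2,6-dimethoxypyrimidin-4-yl)-2,2,2-trifluoroacetamide; 10 1-(benzyloxy)-4-iodo-2-methoxybenzene
Product: 12 racemic 5-[4-(benzyloxy)-3-methoxyphenyl]-6-{[4-(benzyloxy)-3-methoxyphenyl](tert-butyldimethylsilyloxy)methyl}-2,4-dimethoxy-7H-pyrrolo[2,3-d]pyrimidine, via N7-trifluoroacetyl pyrrolopyrimidine 11 (not isolated)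
Conditions: Pd(PPh3)4 (5 mol %), anhydrous K2CO3 (3 equiv), 10 (1.3 equiv), MeCN, 60 °C, Ar; aqueous work-up
Reagents that add atoms: none
Why: Zerovalent palladium from Pd(PPh3)4 inserts into the carbon–iodine bond of 10, and the resulting divalent arylpalladium iodide binds the triple bond of 8 as a π-acid while K2CO3 deprotonates the acidic CF3CONH group; the amide nitrogen then adds anti to the metal at the alkyne carbon remote from the pyrimidine (N7–C6), and the C5-palladated pyrrole so formed reductively eliminates to forge the C5–aryl bond and release zerovalent palladium. The closest known reaction type is the Cacchi aminopalladation–reductive elimination of 2-alkynyltrifluoroacetanilides and of their aminopyridine counterparts with aryl iodides, which gives 2,3-disubstituted indoles and azaindoles with the same catalyst and base. The pyrrole ring closes in the 5-endo-dig mode, the only one available because attack at the proximal alkyne carbon would demand a four-membered ring, so the regiochemistry (nitrogen at C6, aryl at C5) follows from geometry. No stereocentre is created, and the racemic silyloxy-bearing carbon is a spectator. The selectivity needed is aryl transfer ahead of protonolysis of the pyrrolylpalladium species and ahead of any ionisation at the propargylic carbon: dry carbonate in MeCN and a slight excess of 10 serve the first, while the silyl ether, unlike a propargylic ester, is no leaving group for zerovalent palladium and, unlike an ynone carbonyl, does not polarise the alkyne so that the carbon nitrogen must attack becomes the electron-rich one. The N7-trifluoroacetyl group of 11 is an activated acyl azole and is shed to carbonate and water on work-up, giving 12 with a free N7–H.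

Step 8
Reactants: 12 racemic 5-[4-(benzyloxy)-3-methoxyphenyl]-6-{[4-(benzyloxy)-3-methoxyphenyl](tert-butyldimethylsilyloxy)methyl}-2,4-dimethoxy-7H-pyrrolo[2,3-d]pyrimidine
Product: 13 racemic [4-(benzyloxy)-3-methoxyphenyl]{5-[4-(benzyloxy)-3-methoxyphenyl]-2,4-dimethoxy-7H-pyrrolo[2,3-d]pyrimidin-6-yl}methanol
Conditions: TBAF, AcOH, THF, 0 °C to rt
Reagents that add atoms: none
Why: In this fluoride-driven Si–O cleavage the acetic acid buffer keeps the pyrrole N–H protonated and the medium near neutral, so the doubly activated carbinol should neither ionise nor eliminate, and it is taken on without storage.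

Step 9
Reactants: 13 racemic [4-(benzyloxy)-3-methoxyphenyl]{5-[4-(benzyloxy)-3-methoxyphenyl]-2,4-dimethoxy-7H-pyrrolo[2,3-d]pyrimidin-6-yl}methanol
Product: 14 [4-(benzyloxy)-3-methoxyphenyl]{5-[4-(benzyloxy)-3-methoxyphenyl]-2,4-dimethoxy-7H-pyrrolo[2,3-d]pyrimidin-6-yl}methanone
Conditions: activated MnO2, CH2Cl2, rt
Reagents that add atoms: none
Why: Heterogeneous MnO2 oxidation is selective for benzylic and heterobenzylic alcohols, runs under neutral conditions that spare the free N–H, the benzyl ethers and the electron-rich arenes, and removes the only stereocentre of the route.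

Step 10
Reactants: 14 [4-(benzyloxy)-3-methoxyphenyl]{5-[4-(benzyloxy)-3-methoxyphenyl]-2,4-dimethoxy-7H-pyrrolo[2,3-d]pyrimidin-6-yl}methanone
Product: 15 (4-hydroxy-3-methoxyphenyl)[5-(4-hydroxy-3-methoxyphenyl)-2,4-dimethoxy-7H-pyrrolo[2,3-d]pyrimidin-6-yl]methanone
Conditions: H2 (1 atm), 10% Pd/C, THF/MeOH, rt
Reagents that add atoms: none
Why: In this catalytic hydrogenolysis of aryl benzyl ethers the ketone, a vinylogous amide conjugated with the pyrrole nitrogen and a para-oxygenated arene, should resist reduction at 1 atm in neutral solvent, and debenzylating before the acid step avoids benzyl cation transfer to the electron-rich rings.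

Step 11
Reactants: 15 (4-hydroxy-3-methoxyphenyl)[5-(4-hydroxy-3-methoxyphenyl)-2,4-dimethoxy-7H-pyrrolo[2,3-d]pyrimidin-6-yl]methanone
Product: 16 rigidin D, 6-(4-hydroxy-3-methoxybenzoyl)-5-(4-hydroxy-3-methoxyphenyl)-1H-pyrrolo[2,3-d]pyrimidine-2,4(3H,7H)-dione
Conditions: 6 M aq. HCl, 1,4-dioxane, 100 °C, Ar
Reagents that add atoms: water, O
Why: Acid hydrolysis of the two imidate-type methoxy groups at C2 and C4 proceeds by addition of water to the N-protonated pyrimidine and loss of methanol (addition–elimination) to give the lactam tautomers, whereas the two aryl methyl ethers have no such pathway and are inert to aqueous HCl, so the poorly soluble target should separate on cooling.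

## Compound list

1 | 4-(benzyloxy)-3-methoxybenzaldehyde (O-benzylvanillin) | COc1cc(C=O)ccc1OCc1ccccc1 | starting material
2 | ethynylmagnesium bromide | C#C[Mg]Br | starting material
3 | racemic 1-[4-(benzyloxy)-3-methoxyphenyl]prop-2-yn-1-ol | COc1cc(C(O)C#C)ccc1OCc1ccccc1 | intermediate
4 | racemic {1-[4-(benzyloxy)-3-methoxyphenyl]prop-2-yn-1-yl}oxy(tert-butyl)dimethylsilane | COc1cc(C(O[Si](C)(C)C(C)(C)C)C#C)ccc1OCc1ccccc1 | intermediate
5 | 4-amino-2,6-dimethoxypyrimidine | COc1cc(N)nc(OC)n1 | starting material
6 | 4-amino-5-iodo-2,6-dimethoxypyrimidine | COc1nc(OC)c(I)c(N)n1 | intermediate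
7 | racemic 5-{3-[4-(benzyloxy)-3-methoxyphenyl]-3-(tert-butyldimethylsilyloxy)prop-1-ynyl}-2,6-dimethoxypyrimidin-4-amine | COc1cc(C(O[Si](C)(C)C(C)(C)C)C#Cc2c(N)nc(OC)nc2OC)ccc1OCc1ccccc1 | intermediate
8 | racemic N-(5-{3-[4-(benzyloxy)-3-methoxyphenyl]-3-(tert-butyldimethylsilyloxy)prop-1-ynyl}-2,6-dimethoxypyrimidin-4-yl)-2,2,2-trifluoroacetamide | COc1cc(C(O[Si](C)(C)C(C)(C)C)C#Cc2c(NC(=O)C(F)(F)F)nc(OC)nc2OC)ccc1OCc1ccccc1 | intermediate
9 | 4-iodo-2-methoxyphenol | COc1cc(I)ccc1O | starting material
10 | 1-(benzyloxy)-4-iodo-2-methoxybenzene | COc1cc(I)ccc1OCc1ccccc1 | intermediate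
11 | racemic 7-trifluoroacetyl derivative of compound 12 (N7-trifluoroacetyl pyrrolopyrimidine) | COc1cc(C(O[Si](C)(C)C(C)(C)C)c2n(C(=O)C(F)(F)F)c3nc(OC)nc(OC)c3c2-c2ccc(OCc4ccccc4)c(OC)c2)ccc1OCc1ccccc1 | intermediate
12 | racemic 5-[4-(benzyloxy)-3-methoxyphenyl]-6-{[4-(benzyloxy)-3-methoxyphenyl](tert-butyldimethylsilyloxy)methyl}-2,4-dimethoxy-7H-pyrrolo[2,3-d]pyrimidine | COc1cc(C(O[Si](C)(C)C(C)(C)C)c2[nH]c3nc(OC)nc(OC)c3c2-c2ccc(OCc4ccccc4)c(OC)c2)ccc1OCc1ccccc1 | intermediate
13 | racemic [4-(benzyloxy)-3-methoxyphenyl]{5-[4-(benzyloxy)-3-methoxyphenyl]-2,4-dimethoxy-7H-pyrrolo[2,3-d]pyrimidin-6-yl}methanol | COc1cc(C(O)c2[nH]c3nc(OC)nc(OC)c3c2-c2ccc(OCc4ccccc4)c(OC)c2)ccc1OCc1ccccc1 | intermediate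
14 | [4-(benzyloxy)-3-methoxyphenyl]{5-[4-(benzyloxy)-3-methoxyphenyl]-2,4-dimethoxy-7H-pyrrolo[2,3-d]pyrimidin-6-yl}methanone | COc1cc(C(=O)c2[nH]c3nc(OC)nc(OC)c3c2-c2ccc(OCc4ccccc4)c(OC)c2)ccc1OCc1ccccc1 | intermediate
15 | (4-hydroxy-3-methoxyphenyl)[5-(4-hydroxy-3-methoxyphenyl)-2,4-dimethoxy-7H-pyrrolo[2,3-d]pyrimidin-6-yl]methanone | COc1cc(C(=O)c2[nH]c3nc(OC)nc(OC)c3c2-c2ccc(O)c(OC)c2)ccc1O | intermediate
16 | rigidin D | COc1cc(C(=O)c2[nH]c3[nH]c(=O)[nH]c(=O)c3c2-c2ccc(O)c(OC)c2)ccc1O | target

## Step count and risks

Total step count: 11.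
Longest linear sequence: 9 steps (steps 1, 2, 4, 5, 7, 8, 9, 10, 11).

**Risk 1, step 7.**
- Protonolysis of the pyrrolylpalladium species, or palladium-free addition of the amide anion to the alkyne, may outrun aryl transfer. The ring would then close while C5 stays unsubstituted.
- Carbonate may also strip the trifluoroacetyl group before cyclisation.
- The bulky silyloxybenzyl group may slow coordination of the alkyne.

The fallback separates the two bond formations, sets out from 7 and returns to the route at 12. Heating 7 with CuI in DMF at 110 °C should effect a 5-endo-dig hydroamination to the racemic 5-unsubstituted 6-[aryl(silyloxy)methyl]-2,4-dimethoxy-7H-pyrrolo[2,3-d]pyrimidine F1. NIS in DMF at 0 °C should then iodinate the only free pyrrole position to give the racemic 5-iodo pyrrolopyrimidine F2. A Suzuki–Miyaura coupling of F2 with commercial [4-(benzyloxy)-3-methoxyphenyl]boronic acid (PdCl2(dppf), K2CO3, dioxane/H2O, 90 °C) should deliver 12.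

**Risk 2, step 5.**
- Acylation of the weakly nucleophilic amine, which is flanked by the alkyne, may stall.
- The liberated acid may erode the benzylic silyl ether.
- The trifluoroacetyl group may fall off again during isolation.

The fallback reverses the order of acylation and coupling, sets out from 6 and returns to the route at 8. The robust iodide 6 carries no acid-sensitive group and can be acylated under forcing conditions (trifluoroacetic anhydride, pyridine, CH2Cl2, reflux if needed). This should give N-(5-iodo-2,6-dimethoxypyrimidin-4-yl)-2,2,2-trifluoroacetamide F3, which can be purified by crystallisation. F3 is then coupled with alkyne 4 at room temperature (PdCl2(PPh3)2, CuI, Et3N, THF), as is done with 2-iodotrifluoroacetanilides, to give 8 directly.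

**Risk 3, step 11.**
- Hydrolysis of the second methoxy group may become slow once half-hydrolysed material precipitates.
- Forcing the acid treatment invites erosion of the guaiacol methyl ethers.

The fallback sets out from 15 and returns to the route at 16. It breaks the O–CH3 bonds instead of the ring C–O bonds. Iodotrimethylsilane generated from Me3SiCl and NaI in dry MeCN at rt to 40 °C silylates the pyrimidine nitrogens, and iodide then removes the two imidate methyl groups by SN2 attack. Aryl methyl ethers react far more slowly under these conditions. Methanolic work-up removes all silyl groups and should give 16. This fallback makes no compound outside the list (F0).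

## Further compounds

F1 | step 7 | racemic 6-{[4-(benzyloxy)-3-methoxyphenyl](tert-butyldimethylsilyloxy)methyl}-2,4-dimethoxy-7H-pyrrolo[2,3-d]pyrimidine | COc1cc(C(O[Si](C)(C)C(C)(C)C)c2cc3c(OC)nc(OC)nc3[nH]2)ccc1OCc1ccccc1
F2 | step 7 | racemic 6-{[4-(benzyloxy)-3-methoxyphenyl](tert-butyldimethylsilyloxy)methyl}-5-iodo-2,4-dimethoxy-7H-pyrrolo[2,3-d]pyrimidine | COc1cc(C(O[Si](C)(C)C(C)(C)C)c2[nH]c3nc(OC)nc(OC)c3c2I)ccc1OCc1ccccc1
F3 | step 5 | N-(5-iodo-2,6-dimethoxypyrimidin-4-yl)-2,2,2-trifluoroacetamide | COc1nc(OC)c(I)c(NC(=O)C(F)(F)F)n1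
F0 | step 11 | none | none
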